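**Strategy.** The 1,2-dioxane (O1, O2, C3–C6; C3 carries CH2CO2H, C6 is the methoxy ketal carbon) is traced back to a cyclobutane. C3 and C6 are 1,4-related through C4–C5, C6 is at the ketone oxidation level and C3 is a secondary carbon. This is the pattern left when O2 is inserted into the C1–C2 bond of a 2-substituted tertiary cyclobutanol. Cobalt-catalysed aerobic ring expansion does this in one operation, turning the four-membered carbocycle into the six-membered peroxyhemiketal. The precursor carries the complete enyne chain on the carbinol carbon and a glycerol-acetonide arm on C2. That arm is both the masked CH2CO2H and the chiral-pool handle for selecting C3; acidic methanol then sets C6 thermodynamically.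

Key step: step 7

Remark on the chemistry: ring positions are numbered as in the target throughout; O2 capture at the acyclic C3 radical cannot be face-selective, so C3 is selected through the removable (S)-glycerol handle and not induced, and at most half of the material after step 7 can be carried on.

Step 1
Reactants: 1 undec-1-yne
Product: 2 (E)-1-iodoundec-1-ene
Conditions: Cp2Zr(H)Cl, THF, rt; then I2, 0 °C
Reagents that add atoms: iodine, II
Why: Hydrozirconation–iodination: syn addition of Zr–H places Zr on the terminal carbon and iodinolysis of the C–Zr bond goes with retention, so only the E vinyl iodide is expected.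

Step 2
Reactants: 2 (E)-1-iodoundec-1-ene; 3 5-chloropent-1-yne
Product: 4 (6E)-1-chlorohexadec-6-en-4-yne
Conditions: PdCl2(PPh3)2 (cat.), CuI (cat.), Et3N, THF, rt
Reagents that add atoms: none
Why: Sonogashira coupling of a vinyl iodide with a terminal alkyne keeps the E geometry and leaves the primary alkyl chloride untouched.

Step 3
Reactants: 5 (S)-solketal [(4S)-2,2-dimethyl-1,3-dioxolane-4-methanol]
Product: 6 [(4R)-2,2-dimethyl-1,3-dioxolan-4-yl]methyl trifluoromethanesulfonate
Conditions: Tf2O, pyridine, CH2Cl2, −78 → −20 °C, used at once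
Reagents that add atoms: trifluoromethanesulfonic anhydride, O=S(=O)(OS(=O)(=O)C(F)(F)F)C(F)(F)F
Why: Sulfonylation of the primary hydroxyl (triflate formation) does not touch the stereocentre, whose descriptor changes from S to R only because the CIP priorities change.

Step 4
Reactants: 7 cyclobutanone
Product: 8 cyclobutanone N,N-dimethylhydrazone
Conditions: Me2NNH2, AcOH (cat.), EtOH, 60 °C
Reagents that add atoms: N,N-dimethylhydrazine, CN(C)N
Why: Acid-catalysed condensation gives the N,N-dimethylhydrazone, the enolate surrogate needed because the lithium enolate of cyclobutanone self-condenses.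

Step 5
Reactants: 8 cyclobutanone N,N-dimethylhydrazone; 6 [(4R)-2,2-dimethyl-1,3-dioxolan-4-yl]methyl trifluoromethanesulfonate
Product: 11 2-{[(4S)-2,2-dimethyl-1,3-dioxolan-4-yl]methyl}cyclobutan-1-one (both C2 epimers), via lithium azaenolate 9 (not isolated), via alkylated hydrazone 10 (not isolated)
Conditions: LDA, THF, 0 °C; then 6, −78 → 0 °C; then CuCl2, THF–H2O (pH 7 buffer), rt
Reagents that add atoms: water, O
Why: Metalated-hydrazone (azaenolate) alkylation: 9 displaces the primary triflate by SN2 at the CH2 carbon, so the dioxolane stereocentre is carried over unchanged, and buffered Cu(II)-assisted hydrolysis of 10 returns the ketone without opening the acetonide; the new cyclobutane stereocentre is not controlled and need not be, because step 7 destroys it.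

Step 6
Reactants: 4 (6E)-1-chlorohexadec-6-en-4-yne; 11 2-{[(4S)-2,2-dimethyl-1,3-dioxolan-4-yl]methyl}cyclobutan-1-one
Product: 13 2-{[(4S)-2,2-dimethyl-1,3-dioxolan-4-yl]methyl}-1-[(6E)-hexadec-6-en-4-yn-1-yl]cyclobutan-1-ol (mixture of diastereomers), via Grignard reagent 12 (not isolated)
Conditions: 4, Mg, I2 (cat.), THF, reflux; then 11, LaCl3·2LiCl (cat.), THF, −78 → 0 °C; aq NH4Cl
Reagents that add atoms: none
Why: Grignard formation from the primary chloride and 1,2-addition to the strained, electrophilic cyclobutanone (La(III) suppresses enolisation) give the tertiary cyclobutanol; the carbinol stereocentre forms without useful control and is likewise erased in step 7.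

Step 7
Reactants: 13 2-{[(4S)-2,2-dimethyl-1,3-dioxolan-4-yl]methyl}-1-[(6E)-hexadec-6-en-4-yn-1-yl]cyclobutan-1-ol
Product: 15 6-{[(4S)-2,2-dimethyl-1,3-dioxolan-4-yl]methyl}-3-[(6E)-hexadec-6-en-4-yn-1-yl]-1,2-dioxan-3-ol (both epimers at the CH–O carbon and both hemiketal anomers), via open-chain hydroperoxy ketone 14 (not isolated)
Conditions: Co(acac)2 (20 mol %), O2 (1 atm), 1,2-dichloroethane, 40 °C
Reagents that add atoms: dioxygen, O=O
Why: Co(II)/O2 converts the tertiary cyclobutanol into a cobalt(III) alkoxide/alkoxy radical whose strain-driven β-scission breaks the C1–C2 bond on the substituted side, giving a γ-keto secondary alkyl radical at the future C3; this radical captures O2, the peroxyl radical is reduced to hydroperoxide 14 with regeneration of the chain carrier, and the hydroperoxide adds to the ketone. The closest known reaction type is the Co(acac)2/O2 oxidative ring expansion of cyclobutanols to 1,2-dioxan-3-ols, the homologue of the metal-mediated cyclopropanol to 1,2-dioxolan-3-ol expansion. The only ring closed is the 1,2-dioxane, by reversible 6-exo-trig addition of the hydroperoxide oxygen to the C6 carbonyl, so the four cyclobutane carbons plus the two atoms of O2 make up the six-membered ring. Two stereocentres appear: C6 (hemiketal) is dynamic and is fixed only in step 8, and C3 arises by O2 capture at an acyclic radical for which no controlling element exists, so both C3 epimers are expected in comparable amounts, as diastereomers with respect to the (4S)-dioxolane that serves as the handle for their separation in step 8. The step needs regioselective scission, which the C2 substituent secures by making the secondary radical, and chemoselectivity over the enyne, which should hold because no hydride source is present (no Co–H hydrofunctionalisation) and O2 capture is far faster than radical addition to the enyne. All four diastereomers of 13 converge on the same radical, so none of the earlier stereochemical mixtures matters.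

Step 8
Reactants: 15 6-{[(4S)-2,2-dimethyl-1,3-dioxolan-4-yl]methyl}-3-[(6E)-hexadec-6-en-4-yn-1-yl]-1,2-dioxan-3-ol
Product: 16 (2S)-3-[(3S,6R)-6-[(6E)-hexadec-6-en-4-yn-1-yl]-6-methoxy-1,2-dioxan-3-yl]propane-1,2-diol
Conditions: TsOH·H2O (cat.), MeOH, 0 °C → rt; NaHCO3; chromatography on SiO2
Reagents that add atoms: methanol, CO
Why: Acid-catalysed exchange at the peroxyhemiketal carbon through the peroxycarbenium ion is reversible, so C6 settles under thermodynamic control in the anomer with axial OMe (anomeric effect) and both carbon substituents equatorial, i.e. OMe cis to the C3 arm as in the target, while the same acid transfers the isopropylidene group to the solvent (transketalisation); the two C3 epimers, now diastereomeric 1,3-related hydroxy peroxides through the (2S)-carbinol, are separated by chromatography and the (3S,6R,2′S) isomer is taken on.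

Step 9
Reactants: 16 (2S)-3-[(3S,6R)-6-[(6E)-hexadec-6-en-4-yn-1-yl]-6-methoxy-1,2-dioxan-3-yl]propane-1,2-diol
Product: 17 2-[(3S,6R)-6-[(6E)-hexadec-6-en-4-yn-1-yl]-6-methoxy-1,2-dioxan-3-yl]acetaldehyde
Conditions: NaIO4, THF–H2O (pH 7 buffer), 0 °C
Reagents that add atoms: none
Why: Malaprade glycol cleavage under neutral conditions excises the handle's carbinol carbon as formaldehyde and leaves the CH2CHO arm; the dialkyl peroxide and the enyne are inert to periodate, and the absence of base prevents β-elimination of the peroxide from the new aldehyde.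

Step 10
Reactants: 17 2-[(3S,6R)-6-[(6E)-hexadec-6-en-4-yn-1-yl]-6-methoxy-1,2-dioxan-3-yl]acetaldehyde
Product: 18 2-[(3S,6R)-6-[(6E)-hexadec-6-en-4-yn-1-yl]-6-methoxy-1,2-dioxan-3-yl]acetic acid (target)
Conditions: NaClO2, NaH2PO4, 2-methylbut-2-ene, t-BuOH–H2O, 0 °C → rt
Reagents that add atoms: sodium chlorite, [Na+].[O-]Cl=O
Why: Pinnick (chlorite) oxidation converts the aldehyde into the acid at pH 3–4 without touching the peroxyketal, the O–O bond or the enyne (hypochlorite is scavenged by the alkene additive) and without epimerising C3, which could invert only by base-induced retro-oxa-Michael cleavage.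

**Compound list**

1 | undec-1-yne | CCCCCCCCCC#C | starting material
2 | (E)-1-iodoundec-1-ene | CCCCCCCCC/C=C/I | intermediate
3 | 5-chloropent-1-yne | ClCCCC#C | starting material
4 | (6E)-1-chlorohexadec-6-en-4-yne | CCCCCCCCC/C=C/C#CCCCCl | intermediate
5 | (S)-solketal, (4S)-2,2-dimethyl-1,3-dioxolane-4-methanol | OC[C@H]1COC(C)(C)O1 | starting material
6 | [(4R)-2,2-dimethyl-1,3-dioxolan-4-yl]methyl trifluoromethanesulfonate | FC(F)(F)S(=O)(=O)OC[C@H]1COC(C)(C)O1 | intermediate
7 | cyclobutanone | O=C1CCC1 | starting material
8 | cyclobutanone N,N-dimethylhydrazone | CN(C)N=C1CCC1 | intermediate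
9 | lithium azaenolate of 8 (N-lithio-N-cyclobut-1-enyl-N′,N′-dimethylhydrazide) | CN(C)N([Li])C1=CCC1 | intermediate (not isolated)
10 | 2-{[(4S)-2,2-dimethyl-1,3-dioxolan-4-yl]methyl}cyclobutanone N,N-dimethylhydrazone | CN(C)N=C1CCC1C[C@H]1COC(C)(C)O1 | intermediate (not isolated)
11 | 2-{[(4S)-2,2-dimethyl-1,3-dioxolan-4-yl]methyl}cyclobutan-1-one, both C2 epimers | O=C1CCC1C[C@H]1COC(C)(C)O1 | intermediate
12 | [(6E)-hexadec-6-en-4-yn-1-yl]magnesium chloride | CCCCCCCCC/C=C/C#CCCC[Mg]Cl | intermediate (not isolated)
13 | 2-{[(4S)-2,2-dimethyl-1,3-dioxolan-4-yl]methyl}-1-[(6E)-hexadec-6-en-4-yn-1-yl]cyclobutan-1-ol, diastereomer mixture | CCCCCCCCC/C=C/C#CCCCC1(O)CCC1C[C@H]1COC(C)(C)O1 | intermediate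
14 | (11E)-1-[(4S)-2,2-dimethyl-1,3-dioxolan-4-yl]-2-hydroperoxyhenicos-11-en-9-yn-5-one, both C2 epimers | CCCCCCCCC/C=C/C#CCCCC(=O)CCC(OO)C[C@H]1COC(C)(C)O1 | intermediate (not isolated)
15 | 6-{[(4S)-2,2-dimethyl-1,3-dioxolan-4-yl]methyl}-3-[(6E)-hexadec-6-en-4-yn-1-yl]-1,2-dioxan-3-ol, epimers at both ring stereocentres | CCCCCCCCC/C=C/C#CCCCC1(O)CCC(C[C@H]2COC(C)(C)O2)OO1 | intermediate
16 | (2S)-3-[(3S,6R)-6-[(6E)-hexadec-6-en-4-yn-1-yl]-6-methoxy-1,2-dioxan-3-yl]propane-1,2-diol | CCCCCCCCC/C=C/C#CCCC[C@]1(OC)CC[C@@H](C[C@H](O)CO)OO1 | intermediate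
17 | 2-[(3S,6R)-6-[(6E)-hexadec-6-en-4-yn-1-yl]-6-methoxy-1,2-dioxan-3-yl]acetaldehyde | CCCCCCCCC/C=C/C#CCCC[C@]1(OC)CC[C@@H](CC=O)OO1 | intermediate
18 | 2-[(3S,6R)-6-[(6E)-hexadec-6-en-4-yn-1-yl]-6-methoxy-1,2-dioxan-3-yl]acetic acid | CCCCCCCCC/C=C/C#CCCC[C@]1(OC)CC[C@@H](CC(=O)O)OO1 | target

**Step count.** Total: 10 steps. Longest linear sequence: 7 steps (steps 4–10 from cyclobutanone; the branch through steps 1, 2 and 6–10 from undec-1-yne is equally long).

**Steps most likely to fail**

1. Step 7 (key step). What may go wrong: β-scission toward the unsubstituted ring CH2, radical-chain autoxidation of the enyne, or non-productive termination of the peroxyl radical (ketone or alcohol instead of hydroperoxide), so that the O–O unit is not delivered. The fallback sets out from 13 and returns at 15. Hypoiodite (alkoxy-radical) fragmentation of 13 with PhI(OAc)2/I2 under visible light should give the γ-iodo ketone (11E)-1-[(4S)-2,2-dimethyl-1,3-dioxolan-4-yl]-2-iodohenicos-11-en-9-yn-5-one F1. Silver-assisted substitution of the iodide by hydrogen peroxide (ethereal H2O2, AgOCOCF3, 0 °C) should then give hydroperoxide 14, which closes to 15. The peroxide is thus introduced by polar substitution instead of radical O2 capture.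

2. Step 8. What may go wrong: the O2 capture in step 7 has no facial bias, so the wanted C3 epimer is at best half of the material. The remote carbinol may also differentiate the two diols too weakly for clean chromatographic separation. The liberated hydroxyl groups can in addition compete with methanol for the peroxycarbenium ion (bridged internal ketals). The fallback sets out from 15 and returns at 17. A brief ketalisation that keeps the acetonide (PPTS, MeOH, 0 °C) should give the acetonide-protected methyl peroxyketals. Preparative HPLC separates (3R,6S)-6-{[(4S)-2,2-dimethyl-1,3-dioxolan-4-yl]methyl}-3-[(6E)-hexadec-6-en-4-yn-1-yl]-3-methoxy-1,2-dioxane F2 (3S,6R in target numbering) from its diastereomer (3S,6R)-6-{[(4S)-2,2-dimethyl-1,3-dioxolan-4-yl]methyl}-3-[(6E)-hexadec-6-en-4-yn-1-yl]-3-methoxy-1,2-dioxane F3. Periodic acid in Et2O then converts F2 into 17 in one pot (acetonide cleavage and glycol fission), with no free diol stage.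

3. Step 5. What may go wrong: slow SN2 at the β-oxygenated, branched primary carbon, with competing elimination or N-alkylation of the azaenolate, and partial loss of the acetonide during hydrazone hydrolysis. The fallback sets out from 6 and returns at 11. The lithium enolate of N,N-dimethylacetamide is alkylated with 6 to give N,N-dimethyl-3-[(4S)-2,2-dimethyl-1,3-dioxolan-4-yl]propanamide F4. Tf2O/2,4,6-collidine converts F4 into its keteniminium ion, which undergoes [2+2] cycloaddition with ethylene (DCE, reflux) to N-(2-{[(4S)-2,2-dimethyl-1,3-dioxolan-4-yl]methyl}cyclobutylidene)-N-methylmethanaminium trifluoromethanesulfonate F5. Aqueous NaHCO3 hydrolyses F5 to 11.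

Further compounds
F1 | step 7 | (11E)-1-[(4S)-2,2-dimethyl-1,3-dioxolan-4-yl]-2-iodohenicos-11-en-9-yn-5-one | CCCCCCCCC/C=C/C#CCCCC(=O)CCC(I)C[C@H]1COC(C)(C)O1
F2 | step 8 | (3R,6S)-6-{[(4S)-2,2-dimethyl-1,3-dioxolan-4-yl]methyl}-3-[(6E)-hexadec-6-en-4-yn-1-yl]-3-methoxy-1,2-dioxane | CCCCCCCCC/C=C/C#CCCC[C@]1(OC)CC[C@@H](C[C@H]2COC(C)(C)O2)OO1
F3 | step 8 | (3S,6R)-6-{[(4S)-2,2-dimethyl-1,3-dioxolan-4-yl]methyl}-3-[(6E)-hexadec-6-en-4-yn-1-yl]-3-methoxy-1,2-dioxane | CCCCCCCCC/C=C/C#CCCC[C@@]1(OC)CC[C@H](C[C@H]2COC(C)(C)O2)OO1
F4 | step 5 | N,N-dimethyl-3-[(4S)-2,2-dimethyl-1,3-dioxolan-4-yl]propanamide | CN(C)C(=O)CC[C@H]1COC(C)(C)O1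
F5 | step 5 | N-(2-{[(4S)-2,2-dimethyl-1,3-dioxolan-4-yl]methyl}cyclobutylidene)-N-methylmethanaminium trifluoromethanesulfonate | C[N+](C)=C1CCC1C[C@H]1COC(C)(C)O1.[O-]S(=O)(=O)C(F)(F)F
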